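In a one-step world, substrate going straight to target, target climbs as long as substrate lasts. These runs do not climb.

| flask | substrate | partner | temperature | remark | time |
|---|---|---|---|---|---|
| south | 18 mM | 0.90 equiv | −25 °C | run made earlier |  |
| west | 18 mM | 1.4 equiv | −10 °C | run made earlier |  |
| Saturday's | 18 mM | 1.80 equiv | −20 °C |  | 4.0 d |
| Wednesday's | 18 mM | 1.80 equiv | 0 °C |  | 4.0 d |

- south (time / d: target / %): 0.417: 4.8; 0.625: 4.2; 0.833: 4.3; 1.25: 3.8; 2.08: 3.3; 3.00: 3.7; 5.00: 3.9
- west (time / d: target / %): 0.167: 14.5; 0.500: 16.7; 0.833: 15.2; 1.25: 14.5; 1.67: 15.1; 2.50: 15.2; 3.00: 15.8

(readings scatter by 1 percentage point)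

- percent here means substrate units held: one side product counts as two
- candidate steps: substrate -> intermediate; partner + intermediate -> target; substrate + target -> side product

- which flask leads in amount of target, in percent of the substrate charged ("all alike" within 1.5 percentage points) (Saturday's / Wednesday's / all alike)
- how much target is there at the end, in percent of the substrate charged: Saturday's
- how much target is there at the end, in percent of the substrate charged: Wednesday's

1. The readings. South averages 4.00% with 0.90 equiv of partner, and west averages 15.3% with 1.4 equiv. Both stay flat, within the scatter of 1 percentage point, from the first reading. In concentration that is 0.720 mM and 2.75 mM.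

2. First instants. Take substrate → intermediate as slow (the rate-limiting step) and capture by partner as fast. Target is then made at k·c_substrate, and while c_target is small, little of it is lost.

3. Middle. Loss, k′·c_substrate·c_target, grows with c_target until it equals making. Then c_substrate cancels and c_target = k/k′, a concentration containing neither charge.

4. Your figure. −20 °C lies a third of the way from south to west. Interpolating the logarithm gives 1.13 mM: the ceiling, the target concentration at which target is made as fast as it is lost.

5. End. Saturday's charge stands far above this ceiling, so expect target to arrive early and stay at 6.28% of the charge while substrate turns into side product. Extrapolated, Wednesday's ceiling is 6.73 mM, or 37.4%. That is a larger share of the charge than in Saturday's, so expect Wednesday's target to stop somewhere below its ceiling as c_substrate falls.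

6. The forecast. It holds the level “independent of partner and set by temperature alone” and gives 6.4% for Saturday's, slightly above your figure, and 30% for Wednesday's. It names Wednesday's as the leader.

7. The flasks. Wednesday's leads, with 6.45% in Saturday's and 28.9% in Wednesday's.

    substrate → intermediate (k = 5.77 × 10⁻⁶ s⁻¹, Ea = 84.0 kJ mol⁻¹)
    partner + intermediate → target (k = 0.0195 L mol⁻¹ s⁻¹, Ea = 42.0 kJ mol⁻¹)
    substrate + target → side product (k = 0.00509 L mol⁻¹ s⁻¹, Ea = 38.0 kJ mol⁻¹)
    (constants at −20 °C)

Saturday's target is 1.16 mM against your ceiling of 1.13 mM, and at 40.0 d it stands at 6.45%. The forecast's percentage belongs to the 18 mM charge: at 10.2 mM of substrate, with equivalents and time held, Saturday's answer has moved by 5 points. A neighbouring flask goes further, to 7.2 mM at the same temperature. Your ceiling over that charge is 15.7%. That flask ends with 16.1% as target, which is 1.16 mM, and 81.6% as side product.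

All runs were computed for an exercise; the scatter is artificial.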